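I began with the mirror pair.

| flask | left-handed substrate | right-handed substrate | partner | protic impurity | free catalyst | remark | time |
|---|---|---|---|---|---|---|---|
| north | 20 mM | 20 mM | 40 mM | 0.40 mM | 100 µM | the very flask that is asked about, followed so far |  |
| south-west | 20 mM | 20 mM | 40 mM | 0.40 mM | 50 µM | run made earlier |  |
| flask | 20 mM | 20 mM | 40.0 mM | 0.400 mM | 100 µM |  | 12 h |

- north (time / h: right-handed substrate / %, left-handed substrate / %): 0.500: 48.2, 18.8; 1.00: 48.6, 10.0; 1.50: 48.7, 8.0; 2.00: 47.9, 5.5; 2.50: 46.8, 4.9; 3.00: 47.7, 3.2; 4.00: 44.9, 3.3
- south-west (time / h: right-handed substrate / %, left-handed substrate / %): 0.250: 49.7, 33.9; 0.667: 48.6, 23.0; 1.33: 48.6, 13.3; 2.00: 49.2, 9.6; 3.00: 47.0, 8.0; 4.00: 48.9, 6.5; 5.00: 48.4, 3.9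

(scatter of a reading: 1 percentage point)

1. whether the excess of right-handed substrate over left-handed substrate among what is left of the two reaches 80% by 12 h (no / yes)
2. the highest excess of right-handed substrate over left-handed substrate among what is left of the two up to 12 h

- free catalyst is single-handed; left-handed substrate and right-handed substrate are mirror images of each other, charged as a racemate, each of them at the stated concentration

Let L and S be the left-handed and right-handed substrate in percent of the pair charged, each starting at 50.0%. The last two readings of each run averaged L = 4.23% and S = 47.5%, which gave a reading of 47.7 for s, the selectivity factor: the e-foldings L loses for each e-folding S loses.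

The excess (S−L)/(S+L) reaches 80% when S/L = 9.00, so L had to fall to about 5.27%. The north flask read 4.9% at 2.50 h, lower than that, so I answered yes.

But s carries no clock. The south-west run, with half the catalyst, read 9.6% at 2.00 h, close to the north flask's 10.0% at 1.00 h. Between the north flask's readings at 1.00 h and 4.00 h the reciprocal of L rose on average at 6.77 h⁻¹, though those readings scatter widely about a straight line. I assumed that straight line as far as 12 h, and it gave L = 1.18%; s then gave S = 46.2%, and so an excess of 95.0%, which I took as my estimate of the top.

The forecast answered yes with a top of 94%, between 87% and 97.5%, noting that “no true plateau is proven”.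

The north flask gave yes, with a top of 97.4%.

    partner + protic impurity → quenched reagent (k = 1000 M⁻¹ h⁻¹)
    partner + free catalyst + left-handed substrate → free catalyst + left-handed product (k = 1.60 × 10⁶ M⁻² h⁻¹)
    partner + free catalyst + right-handed substrate → free catalyst + right-handed product (k = 26000 M⁻² h⁻¹)
    partner ⇌ dormant form (K = 1.30, k = 4.60 h⁻¹)
    2 free catalyst → spent catalyst (k = 4500 M⁻¹ h⁻¹)

At 12.0 h the north flask held L = 0.605%, lower than my line's value, with free catalyst at 8.47% of its charge. When the excess reached 80% at 1.94 h, s put S at 47.7%, and the north flask held 48.2%.

The numbers in the tables were computed with constants of no real substance, and the scatter is random.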